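All runs are simulated with made-up constants, noise included.

We want the product at the end of this flask, and the earlier runs suggest that one subtraction on the charges gets us close to it.

in all of them: solid substrate 0.050 M

|  | partner | protic impurity | remark | time |
|---|---|---|---|---|
| birch | 0.050 M | 0.50 mM | run made earlier |  |
| maple | 0.050 M | 2 mM | run made earlier |  |
| flask | 0.0500 M | 1.00 mM |  | 12 d |

| run | time / d | solid substrate / % | product / % |
|---|---|---|---|
| birch | 1.67 | 0.1 | 94.9 |
| birch | 4.00 | 0.2 | 97.6 |
| birch | 8.00 | 0 | 98.4 |
| birch | 12.0 | 0 | 98.6 |
| maple | 1.67 | 0 | 92.8 |
| maple | 4.00 | 0 | 95.4 |
| maple | 8.00 | 0.1 | 95.6 |
| maple | 12.0 | 0 | 95.9 |

(readings scatter by 0.3 percentage points)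

* why nothing more happens at 12 d, or that something still does (for what has run out or reacted, a solid counts together with what of it has only dissolved) (the partner has run out first / it is still moving / forward and back rates have come level)
* part of the solid substrate that has turned into other species by 12 d (what has only dissolved does not count)
* how much product there is at 12 d, in percent of the solid substrate charged
* amount of product if the flask were left three thousand times as long, in percent of the solid substrate charged

- solid substrate is a solid; its amount is given per volume of the solution
- at the start none of the solid substrate is in solution
- what has only dissolved of solid substrate counts as not reacted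
- the reaction counts as stopped when no species that holds the solid substrate changes by six tenths of a point or more over the second half of the time

We take the protic impurity first, the one setting the runs have turned. If it destroys partner one for one, then in this flask the charged [partner] less the charged [protic impurity], as a share of the charged solid substrate, comes to 98.0%, and we call this share the usable partner. By hand the same share is 99.0% for birch and 96.0% for maple, a step of 3 percentage points, while their last product readings, 98.6% and 95.9%, differ by 2.7 points, with a scatter of 0.3 points on each reading.

Time should do little once the usable partner is consumed, and from 8.00 d to 12.0 d the product gains 0.2 points in birch and 0.3 points in maple.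

Partner and solid substrate were not turned in the runs, but by hand the crossing lies where usable partner equals the solid substrate charged. This flask stands just below it, with 0.0490 M of usable partner against 0.050 M, which makes partner the limiting reagent, so we commit to product a little under 98.0%.

The forecast says the partner has run out first, with 97.9% converted, 97.9% of product at 12 d and 98% in the long run, holding that “the end point is not an equilibrium”.

The flask gives this answer: the partner has run out first, with 98.2% converted, 97.9% of product, and 98.0% in the long run.

    2 solid substrate → homo dimer (k = 6.60 × 10⁻⁶ M⁻¹ s⁻¹)
    dissolved substrate + partner → product (k = 0.00310 M⁻¹ s⁻¹)
    partner + protic impurity → quenched reagent (k = 0.0350 M⁻¹ s⁻¹)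
    solid substrate ⇌ dissolved substrate, rate k4*(cs4 - [dissolved substrate]) while solid is left; crystals form when [dissolved substrate] > cs4 (solubility = 33.0 mM, k = 1.70 × 10⁻⁴ s⁻¹)

In this flask the usable partner of 98.0%, less the 0.12% of partner still free at 12.0 d, comes to 97.9%. The neighbouring flask is this one with 0.030 M of partner, so its usable partner is 58.0%, lower than the 98.0% here. That neighbour ends with 58.0% of product and its partner at 0% of its charge, while 42% of its solid substrate stays unreacted, standing at 12.0 d as 41.7% of dissolved substrate.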